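**Strategy.** Everything rests on cutting the two bonds at the neighbouring ring B carbons C1′ and C6′: C2–C1′ to the benzofuran and C6′–CH2 to the prenyl chain. The key step exploits the C5′ methoxy group beside this C1′/C6′ pair: a 3-methoxy-5-silyloxybenzyne, released from a fluoroarene lithiated between F and OMe, takes up a 2-lithiobenzofuran at C1′ and leaves a methoxy-stabilised C6′ anion that copper prenylates, so both substituents arrive in one pot. The precursors are a 2-bromo-7-(1,1-dimethylallyl)benzofuran bis-TBS ether, made from phloroglucinol through an aryl prenyl ether Claisen rearrangement, ortho-formylation, dibromo-olefination and copper-catalysed ring closure, and the TIPS ether of 3-fluoro-5-methoxyphenol; fluoride finally frees the three phenols.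

Key step: step 8

Remark: the target is achiral and neither alkene is stereogenic. The benzofuran is numbered O1, C2, C3, C3a, C4–C7, C7a, with OH on C4 and C6 and the 1,1-dimethylallyl group on C7. Ring B is numbered C1′ (bonded to C2), C3′ (OH), C5′ (OMe), C6′ (prenyl); the systematic names below number this ring from the other side.

**Step 1**
Reactants: 1 phloroglucinol
Product: 2 3,5-bis(tert-butyldimethylsilyloxy)phenol
Conditions: TBSCl (2.0 equiv), imidazole, DMF, 0 °C to rt
Reagents that add atoms: tert-butyldimethylsilyl chloride, CC(C)(C)[Si](C)(C)Cl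
Why: Silyl ether formation; on the threefold-symmetric triol the silylation is statistical, so two equivalents of TBSCl should give the bis-ether as the main product, separable by chromatography from the mono- and tris-ethers, which can be recycled.

**Step 2**
Reactants: 2 3,5-bis(tert-butyldimethylsilyloxy)phenol; 3 3-methylbut-2-en-1-ol (prenol)
Product: 4 1-(3-methylbut-2-enyloxy)-3,5-bis(tert-butyldimethylsilyloxy)benzene
Conditions: PPh3, DIAD, THF, 0 °C to rt
Reagents that add atoms: none
Why: Mitsunobu etherification activates the primary allylic alcohol under neutral conditions, so the phenol should be O-alkylated without the C-alkylation of the phloroglucinol nucleus or the loss of aryl silyl ethers that carbonate-mediated alkylation would risk.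

**Step 3**
Reactants: 4 1-(3-methylbut-2-enyloxy)-3,5-bis(tert-butyldimethylsilyloxy)benzene
Product: 5 2-(2-methylbut-3-en-2-yl)-3,5-bis(tert-butyldimethylsilyloxy)phenol
Conditions: N,N-diethylaniline, 190 °C, argon
Reagents that add atoms: none
Why: Aromatic Claisen rearrangement: the [3,3] shift inverts the prenyl group and delivers it to either of the two equivalent ortho carbons, so a single 1,1-dimethylallyl phenol should result with its free hydroxyl exactly beside the new quaternary carbon, the basic solvent favouring rearomatisation over a second shift to the para position.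

**Step 4**
Reactants: 5 2-(2-methylbut-3-en-2-yl)-3,5-bis(tert-butyldimethylsilyloxy)phenol
Product: 6 2-hydroxy-3-(2-methylbut-3-en-2-yl)-4,6-bis(tert-butyldimethylsilyloxy)benzaldehyde
Conditions: MgCl2, Et3N, (CH2O)n, THF, reflux
Reagents that add atoms: paraformaldehyde (source of formaldehyde), C=O
Why: Magnesium-mediated ortho-formylation (Casnati–Skattebøl): the magnesium phenoxide directs formaldehyde to the only free ortho carbon, the other being blocked by the tert-alkyl group as in the well-behaved 2-tert-butylphenol case, and a second formaldehyde oxidises the benzylic alkoxide to the aldehyde.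

**Step 5**
Reactants: 6 2-hydroxy-3-(2-methylbut-3-en-2-yl)-4,6-bis(tert-butyldimethylsilyloxy)benzaldehyde; 7 carbon tetrabromide
Product: 8 2-(2,2-dibromoethenyl)-6-(2-methylbut-3-en-2-yl)-3,5-bis(tert-butyldimethylsilyloxy)phenol
Conditions: PPh3, Et3N, CH2Cl2, 0 °C
Reagents that add atoms: none
Why: Ramirez dibromo-olefination (first stage of the Corey–Fuchs sequence): the ylide Ph3P=CBr2 formed from PPh3 and CBr4 undergoes a Wittig reaction with the aldehyde, Et3N buffering the free phenol as is usual for salicylaldehydes, while aryl silyl ethers and the isolated terminal alkene are inert.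

**Step 6**
Reactants: 8 2-(2,2-dibromoethenyl)-6-(2-methylbut-3-en-2-yl)-3,5-bis(tert-butyldimethylsilyloxy)phenol
Product: 9 2-bromo-7-(2-methylbut-3-en-2-yl)-4,6-bis(tert-butyldimethylsilyloxy)benzofuran
Conditions: CuI (5 mol %), K3PO4, anhydrous THF, 80 °C
Reagents that add atoms: none
Why: Copper-catalysed intramolecular Ullmann-type C–O coupling: the phenoxide displaces the vinylic bromide that lies cis to the arene in a five-membered ring closure and the second bromine remains as the C2 handle, a known route from 2-(2,2-dibromovinyl)phenols to 2-bromobenzofurans.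

**Step 7**
Reactants: 10 3-fluoro-5-methoxyphenol
Product: 11 1-fluoro-3-methoxy-5-(triisopropylsilyloxy)benzene
Conditions: TIPSCl, imidazole, DMF, rt
Reagents that add atoms: triisopropylsilyl chloride, CC(C)[Si](Cl)(C(C)C)C(C)C
Why: Standard silyl ether formation; the bulky TIPS group resists organolithium reagents, discourages lithiation at the two carbons next to it and falls to fluoride together with the TBS ethers.

**Step 8**
Reactants: 9 2-bromo-7-(2-methylbut-3-en-2-yl)-4,6-bis(tert-butyldimethylsilyloxy)benzofuran; 11 1-fluoro-3-methoxy-5-(triisopropylsilyloxy)benzene; 12 prenyl bromide (1-bromo-3-methylbut-2-ene)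
Product: 17 2-[3-methoxy-2-(3-methylbut-2-enyl)-5-(triisopropylsilyloxy)phenyl]-7-(2-methylbut-3-en-2-yl)-4,6-bis(tert-butyldimethylsilyloxy)benzofuran, via 2-lithiobenzofuran 13 (not isolated), via lithiated fluoroarene 14 (not isolated), via 3-methoxy-5-silyloxybenzyne 15 (not isolated), via C6′-lithiobiaryl 16 (not isolated)
Conditions: (a) 11, s-BuLi (1.0 equiv), THF, −78 °C; (b) 9 (1.3 equiv), t-BuLi (2.6 equiv), THF, −78 °C; (c) combine, −78 to 0 °C; (d) CuBr·SMe2 (20 mol %), prenyl bromide, −40 °C to rt
Reagents that add atoms: none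
Why: Bromine–lithium exchange turns 9 into 13 while s-BuLi removes the proton of 11 between F and OMe to give 14; on warming, 14 loses LiF and forms aryne 15, whose strained bond spans C1′–C6′. Lithium reagent 13 adds to C1′, making C2–C1′ and the C6′ aryllithium 16, which after transmetalation to copper displaces bromide from the primary carbon of prenyl bromide and so makes C6′–CH2. The closest known reaction type is the addition of aryllithiums to 3-methoxybenzynes generated from ortho-lithiated fluoroarenes with electrophilic capture of the resulting 2-lithiobiaryl, joined to the copper-catalysed allylation of aryllithiums. No ring is closed and no stereocentre is created. Three selectivities are needed: lithiation at the carbon flanked by the two strongest acidifying groups (F and OMe) and not beside the shielding TIPS ether; attack on the aryne carbon remote from OMe, which is the less hindered end and places the carbanion where the adjacent oxygen stabilises it inductively; and linear allylation, which the doubly ortho-substituted arylcopper should prefer because attack at the tertiary terminus would build a quaternary carbon in a crowded pocket. Capture of 15 by the unhindered 13, used in slight excess, should outrun capture by the hindered species 14 and 16.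

**Step 9**
Reactants: 17 2-[3-methoxy-2-(3-methylbut-2-enyl)-5-(triisopropylsilyloxy)phenyl]-7-(2-methylbut-3-en-2-yl)-4,6-bis(tert-butyldimethylsilyloxy)benzofuran
Product: 18 2-[5-hydroxy-3-methoxy-2-(3-methylbut-2-enyl)phenyl]-7-(2-methylbut-3-en-2-yl)benzofuran-4,6-diol (CNP0169501.0)
Conditions: TBAF (3.5 equiv), AcOH (3.5 equiv), THF, 0 °C to rt, argon
Reagents that add atoms: none
Why: Fluoride-mediated desilylation driven by Si–F bond formation removes all three aryl silyl ethers, and buffering with acetic acid keeps the electron-rich phenols protonated while avoiding the strong acid that could add the C6 hydroxyl across the neighbouring 1,1-dimethylallyl alkene.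

**Compound list**

1 | phloroglucinol | Oc1cc(O)cc(O)c1 | starting material
2 | 3,5-bis(tert-butyldimethylsilyloxy)phenol | CC(C)(C)[Si](C)(C)Oc1cc(O)cc(O[Si](C)(C)C(C)(C)C)c1 | intermediate
3 | 3-methylbut-2-en-1-ol (prenol) | CC(C)=CCO | starting material
4 | 1-(3-methylbut-2-enyloxy)-3,5-bis(tert-butyldimethylsilyloxy)benzene | CC(C)=CCOc1cc(O[Si](C)(C)C(C)(C)C)cc(O[Si](C)(C)C(C)(C)C)c1 | intermediate
5 | 2-(2-methylbut-3-en-2-yl)-3,5-bis(tert-butyldimethylsilyloxy)phenol | C=CC(C)(C)c1c(O)cc(O[Si](C)(C)C(C)(C)C)cc1O[Si](C)(C)C(C)(C)C | intermediate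
6 | 2-hydroxy-3-(2-methylbut-3-en-2-yl)-4,6-bis(tert-butyldimethylsilyloxy)benzaldehyde | C=CC(C)(C)c1c(O)c(C=O)c(O[Si](C)(C)C(C)(C)C)cc1O[Si](C)(C)C(C)(C)C | intermediate
7 | carbon tetrabromide | BrC(Br)(Br)Br | starting material
8 | 2-(2,2-dibromoethenyl)-6-(2-methylbut-3-en-2-yl)-3,5-bis(tert-butyldimethylsilyloxy)phenol | C=CC(C)(C)c1c(O)c(C=C(Br)Br)c(O[Si](C)(C)C(C)(C)C)cc1O[Si](C)(C)C(C)(C)C | intermediate
9 | 2-bromo-7-(2-methylbut-3-en-2-yl)-4,6-bis(tert-butyldimethylsilyloxy)benzofuran | C=CC(C)(C)c1c(O[Si](C)(C)C(C)(C)C)cc(O[Si](C)(C)C(C)(C)C)c2cc(Br)oc12 | intermediate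
10 | 3-fluoro-5-methoxyphenol | COc1cc(O)cc(F)c1 | starting material
11 | 1-fluoro-3-methoxy-5-(triisopropylsilyloxy)benzene | COc1cc(F)cc(O[Si](C(C)C)(C(C)C)C(C)C)c1 | intermediate
12 | prenyl bromide (1-bromo-3-methylbut-2-ene) | CC(C)=CCBr | starting material
13 | [7-(2-methylbut-3-en-2-yl)-4,6-bis(tert-butyldimethylsilyloxy)benzofuran-2-yl]lithium | C=CC(C)(C)c1c(O[Si](C)(C)C(C)(C)C)cc(O[Si](C)(C)C(C)(C)C)c2cc([Li])oc12 | intermediate
14 | [2-fluoro-6-methoxy-4-(triisopropylsilyloxy)phenyl]lithium | COc1cc(O[Si](C(C)C)(C(C)C)C(C)C)cc(F)c1[Li] | intermediate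
15 | 3-methoxy-5-(triisopropylsilyloxy)benzyne | COC1=CC(O[Si](C(C)C)(C(C)C)C(C)C)=CC#C1 | intermediate
16 | {2-[7-(2-methylbut-3-en-2-yl)-4,6-bis(tert-butyldimethylsilyloxy)benzofuran-2-yl]-6-methoxy-4-(triisopropylsilyloxy)phenyl}lithium | C=CC(C)(C)c1c(O[Si](C)(C)C(C)(C)C)cc(O[Si](C)(C)C(C)(C)C)c2cc(-c3cc(O[Si](C(C)C)(C(C)C)C(C)C)cc(OC)c3[Li])oc12 | intermediate
17 | 2-[3-methoxy-2-(3-methylbut-2-enyl)-5-(triisopropylsilyloxy)phenyl]-7-(2-methylbut-3-en-2-yl)-4,6-bis(tert-butyldimethylsilyloxy)benzofuran | C=CC(C)(C)c1c(O[Si](C)(C)C(C)(C)C)cc(O[Si](C)(C)C(C)(C)C)c2cc(-c3cc(O[Si](C(C)C)(C(C)C)C(C)C)cc(OC)c3CC=C(C)C)oc12 | intermediate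
18 | 2-[5-hydroxy-3-methoxy-2-(3-methylbut-2-enyl)phenyl]-7-(2-methylbut-3-en-2-yl)benzofuran-4,6-diol (CNP0169501.0) | C=CC(C)(C)c1c(O)cc(O)c2cc(-c3cc(O)cc(OC)c3CC=C(C)C)oc12 | target

**Step count.** Total: 9 steps. Longest linear sequence: 8 steps (steps 1–6, 8 and 9); step 7 is the one-step side branch.

**Steps most likely to fail**

Step 8. The benzyne may be captured by its own lithiated precursor or by the newly formed biaryllithium instead of by the benzofuranyllithium, giving oligo-arylation. The C6′ anion may also pick up a proton before it is allylated, or the allylic substitution may leak to the tertiary terminus. The fallback makes the two bonds separately by known cross-coupling chemistry; it sets out from 9 and from purchased 3-bromo-5-methoxyphenol (COc1cc(O)cc(Br)c1) and comes back at 17. The bromophenol would be silylated with TIPSCl and imidazole to 1-bromo-3-methoxy-5-(triisopropylsilyloxy)benzene F1. LiN(iPr)2 in THF at −78 °C should remove the proton between Br and OMe to give [2-bromo-6-methoxy-4-(triisopropylsilyloxy)phenyl]lithium F2, which is kept cold so that it cannot lose LiBr. F2 would be allylated with prenyl bromide 12 under CuBr·SMe2 catalysis to 1-bromo-3-methoxy-2-(3-methylbut-2-enyl)-5-(triisopropylsilyloxy)benzene F3. In a second flask 9 would be converted by t-BuLi into 13 and by ZnCl2 into [7-(2-methylbut-3-en-2-yl)-4,6-bis(tert-butyldimethylsilyloxy)benzofuran-2-yl]zinc chloride F4. A Negishi coupling of F4 with F3 (Pd(OAc)2, SPhos, THF, 60 °C) should then give 17.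

Step 3. At 190 °C the liberated electron-rich phenol may keep reacting, through ene-type isomerisation of the new side chain or ring closure of the hydroxyl onto the alkene, and the allyl unit may travel on to the para carbon through a second [3,3] shift. The fallback runs the rearrangement on a salicylaldehyde ether at low temperature; it sets out from 2 and comes back at 6, bypassing 4 and 5. Magnesium-mediated ortho-formylation of 2 (MgCl2, Et3N, paraformaldehyde, THF, reflux) would give 2-hydroxy-4,6-bis(tert-butyldimethylsilyloxy)benzaldehyde F5. Mitsunobu etherification with prenol 3 (PPh3, DIAD) would give 2-(3-methylbut-2-enyloxy)-4,6-bis(tert-butyldimethylsilyloxy)benzaldehyde F6. A Claisen rearrangement catalysed by Eu(fod)3, europium tris(6,6,7,7,8,8,8-heptafluoro-2,2-dimethyloctane-3,5-dionate), in CHCl3 at 60 °C should move the allyl group to the only free ortho carbon. The new hydroxyl is at once tied up in a hydrogen bond to the formyl group, which should suppress further reaction, and the product is 6.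

Step 5. The acidic, hydrogen-bonded phenol may protonate the dibromomethylene ylide so that the hindered, electron-rich aldehyde is olefinated only sluggishly, and the bromophosphonium by-product may attack the free hydroxyl. The fallback masks the phenol for the olefination; it sets out from 6 and comes back at 8. TMSCl and Et3N in CH2Cl2 would give 3-(2-methylbut-3-en-2-yl)-4,6-bis(tert-butyldimethylsilyloxy)-2-(trimethylsilyloxy)benzaldehyde F7. Olefination with CBr4, PPh3 and zinc dust, which removes the bromophosphonium species, would give [2-(2,2-dibromoethenyl)-6-(2-methylbut-3-en-2-yl)-3,5-bis(tert-butyldimethylsilyloxy)phenoxy]trimethylsilane F8. Brief methanolysis with citric acid in MeOH at 0 °C should cleave only the labile aryl trimethylsilyl ether and return 8.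

**Further compounds**

F1 | step 8 | 1-bromo-3-methoxy-5-(triisopropylsilyloxy)benzene | COc1cc(Br)cc(O[Si](C(C)C)(C(C)C)C(C)C)c1
F2 | step 8 | [2-bromo-6-methoxy-4-(triisopropylsilyloxy)phenyl]lithium | COc1cc(O[Si](C(C)C)(C(C)C)C(C)C)cc(Br)c1[Li]
F3 | step 8 | 1-bromo-3-methoxy-2-(3-methylbut-2-enyl)-5-(triisopropylsilyloxy)benzene | COc1cc(O[Si](C(C)C)(C(C)C)C(C)C)cc(Br)c1CC=C(C)C
F4 | step 8 | [7-(2-methylbut-3-en-2-yl)-4,6-bis(tert-butyldimethylsilyloxy)benzofuran-2-yl]zinc chloride | C=CC(C)(C)c1c(O[Si](C)(C)C(C)(C)C)cc(O[Si](C)(C)C(C)(C)C)c2cc([Zn]Cl)oc12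
F5 | step 3 | 2-hydroxy-4,6-bis(tert-butyldimethylsilyloxy)benzaldehyde | O=Cc1c(O)cc(O[Si](C)(C)C(C)(C)C)cc1O[Si](C)(C)C(C)(C)C
F6 | step 3 | 2-(3-methylbut-2-enyloxy)-4,6-bis(tert-butyldimethylsilyloxy)benzaldehyde | CC(C)=CCOc1cc(O[Si](C)(C)C(C)(C)C)cc(O[Si](C)(C)C(C)(C)C)c1C=O
F7 | step 5 | 3-(2-methylbut-3-en-2-yl)-4,6-bis(tert-butyldimethylsilyloxy)-2-(trimethylsilyloxy)benzaldehyde | C=CC(C)(C)c1c(O[Si](C)(C)C)c(C=O)c(O[Si](C)(C)C(C)(C)C)cc1O[Si](C)(C)C(C)(C)C
F8 | step 5 | [2-(2,2-dibromoethenyl)-6-(2-methylbut-3-en-2-yl)-3,5-bis(tert-butyldimethylsilyloxy)phenoxy]trimethylsilane | C=CC(C)(C)c1c(O[Si](C)(C)C)c(C=C(Br)Br)c(O[Si](C)(C)C(C)(C)C)cc1O[Si](C)(C)C(C)(C)C
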